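**Retrosynthetic overview**
1. Chrysomutanin 31 ⇐ bis-silyl ether 30 ⇐ macrocyclic C5'-sulfone 29 (desilylation; palladium-catalysed hydride desulfonylation).
2. 29 ⇐ open-chain 27 by closing the 14-membered ring at the C4'–C5' CH2–CH2 bond: an α-sulfonyl carbanion at C5' displaces an allylic chloride at C4'. Enabling feature: C4'–C5' is the saturated link of the skipped diene C2'=C3'–C4'–C5'–C6'=C7', so both carbons are allylic, and the two arms sit ortho on the benzene ring (C5–C1' and C6–O–C11').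
3. 27 ⇐ dihydroisocoumarin triol 15 + 3-bromo-3-methylbutan-2-one (tertiary aryl ether) + two copies of one Z-alkenyl iodide 2 (Suzuki for C1'–C2', enolate allylation for C8'–C9', Negishi for C5'–C6'). Both Z alkenes come from 2 by stereoretentive couplings; C10' is set by CBS reduction.
4. 15 ⇐ 5-bromoresorcinol + (R)-propylene oxide (C3); symmetric dibromination, then carboxylation/lactonisation of one bromide leaves the other as the C5 handle.
5. Ring order: benzene (from the starting material) → δ-lactone (step 6) → 14-membered ring (step 17).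

Key step: step 17

Remark: both trisubstituted alkenes are taken as drawn in the SMILES, i.e. Z (C1' cis to C4', C5' cis to C8'); locants 1–8a refer to the dihydroisocoumarin, C1' (benzylic CH2) to C11' (ether carbon) to the C15 chain; TBS = tert-butyldimethylsilyl, MOM = methoxymethyl, Bpin = pinacolatoboryl.

Step 1
Reactants: 1 prop-2-yn-1-ol
Product: 2 (2Z)-3-iodo-2-methylprop-2-en-1-ol
Conditions: MeMgBr (2.5 equiv), CuI (10 mol%), THF, −10 °C → rt; then I2, THF, −20 °C; sat. NH4Cl
Reagents that add atoms: methylmagnesium bromide C[Mg]Br; iodine II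
Why: Copper-catalysed anti-carbomagnesiation of the propargylic alkoxide (the magnesium ends up cis to the CH2O group through a five-membered chelate) followed by iodinolysis with retention gives the Z iodoalkene that later supplies both trisubstituted alkenes.

Step 2
Reactants: 2 (2Z)-3-iodo-2-methylprop-2-en-1-ol
Product: 3 (1Z)-3-bromo-1-iodo-2-methylprop-1-ene
Conditions: PBr3 (0.4 equiv), Et2O, 0 °C
Reagents that add atoms: phosphorus tribromide BrP(Br)Br
Why: Bromination of a primary allylic alcohol with PBr3 (SN2 on the phosphite ester) leaves the alkenyl iodide and the alkene geometry unchanged.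

Step 3
Reactants: 4 5-bromobenzene-1,3-diol
Product: 5 1-bromo-3,5-bis(methoxymethoxy)benzene
Conditions: MOMCl (2.4 equiv), i-Pr2NEt, CH2Cl2, 0 °C → rt
Reagents that add atoms: chloromethyl methyl ether COCCl
Why: Base-mediated O-alkylation of both phenols with MOMCl gives acetal ethers that should survive the Grignard, bromination, lithiation and Suzuki steps and keep the arene symmetric.

Step 4
Reactants: 5 1-bromo-3,5-bis(methoxymethoxy)benzene; 6 (R)-2-methyloxirane
Product: 8 (2R)-1-[3,5-bis(methoxymethoxy)phenyl]propan-2-ol, via aryl Grignard reagent 7 (not isolated)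
Conditions: Mg, THF, rt; CuI (10 mol%), 6 (1.2 equiv), −30 → 0 °C; sat. NH4Cl
Reagents that add atoms: none
Why: Copper-catalysed opening of the terminal epoxide by the aryl Grignard reagent occurs at the CH2 carbon (SN2), so the stereocenter of 6 becomes C3 of the lactone without being touched.

Step 5
Reactants: 8 (2R)-1-[3,5-bis(methoxymethoxy)phenyl]propan-2-ol
Product: 9 (2R)-1-[2,6-dibromo-3,5-bis(methoxymethoxy)phenyl]propan-2-ol
Conditions: NBS (2.05 equiv), MeCN, 0 °C → rt
Reagents that add atoms: N-bromosuccinimide O=C1CCC(=O)N1Br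
Why: Electrophilic aromatic bromination should go twice to the equivalent positions next to the side chain (each ortho to one and para to the other ether oxygen), the position between the two ether groups being the most hindered.

Step 6
Reactants: 9 (2R)-1-[2,6-dibromo-3,5-bis(methoxymethoxy)phenyl]propan-2-ol
Product: 12 (3R)-5-bromo-6,8-bis(methoxymethoxy)-3-methyl-3,4-dihydroisochromen-1-one, via aryllithium alkoxide 10 (not isolated), via hydroxy acid 11 (not isolated)
Conditions: n-BuLi (2.1 equiv), THF, −78 °C; CO2 (gas), −78 °C → rt; AcOH; then EDCI·HCl, DMAP (cat.), CH2Cl2, rt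
Reagents that add atoms: carbon dioxide O=C=O
Why: After deprotonation of the alcohol, bromine–lithium exchange at one of the two equivalent bromines, carboxylation and carbodiimide lactonisation (acyl activation, C3 untouched) close the lactone ring in the 6-exo-trig mode, and the symmetry of 9 fixes the remaining bromine at C5.

Step 7
Reactants: 12 (3R)-5-bromo-6,8-bis(methoxymethoxy)-3-methyl-3,4-dihydroisochromen-1-one; 2 (2Z)-3-iodo-2-methylprop-2-en-1-ol
Product: 14 (3R)-5-[(2Z)-4-hydroxy-3-methylbut-2-enyl]-6,8-bis(methoxymethoxy)-3-methyl-3,4-dihydroisochromen-1-one, via benzylboronate 13 (not isolated)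
Conditions: CH2(Bpin)2 (1.3 equiv), Pd[P(t-Bu)3]2 (5 mol%), KOH (aq), 1,4-dioxane, rt → 40 °C; then 2 (1.5 equiv), KOH (aq), 60 °C; NaH2PO4 (aq) work-up
Reagents that add atoms: bis(pinacolatoboryl)methane CC1(C)OB(CB2OC(C)(C)C(C)(C)O2)OC1(C)C
Why: Two Suzuki–Miyaura couplings in one pot: the gem-diborylmethane transfers a CH2Bpin unit to the aryl bromide, and benzylboronate 13 then couples with alkenyl iodide 2 with retention of the Z geometry, because oxidative addition and reductive elimination at the sp2 carbon are stereoretentive.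

Step 8
Reactants: 14 (3R)-5-[(2Z)-4-hydroxy-3-methylbut-2-enyl]-6,8-bis(methoxymethoxy)-3-methyl-3,4-dihydroisochromen-1-one
Product: 15 (3R)-6,8-dihydroxy-5-[(2Z)-4-hydroxy-3-methylbut-2-enyl]-3-methyl-3,4-dihydroisochromen-1-one
Conditions: HCl (3 M aq), MeOH, rt → 40 °C
Reagents that add atoms: none
Why: Acid-catalysed acetal cleavage removes both MOM groups (and re-closes any lactone opened by hydroxide in step 7), while the primary allylic alcohol and the trisubstituted alkene should not be ionised by dilute acid at this temperature.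

Step 9
Reactants: 15 (3R)-6,8-dihydroxy-5-[(2Z)-4-hydroxy-3-methylbut-2-enyl]-3-methyl-3,4-dihydroisochromen-1-one; 16 3-bromo-3-methylbutan-2-one
Product: 17 (3R)-8-hydroxy-5-[(2Z)-4-hydroxy-3-methylbut-2-enyl]-3-methyl-6-[(2-methyl-3-oxobutan-2-yl)oxy]-3,4-dihydroisochromen-1-one
Conditions: 16 (1.3 equiv), K2CO3, DMF, 50 °C
Reagents that add atoms: none
Why: Williamson-type O-alkylation of the phenoxide with a tertiary alpha-bromo ketone (substitution assisted by the adjacent carbonyl) forms the tertiary aryl ether; only the 6-OH should react, since the 8-OH is held in a hydrogen bond to the lactone carbonyl and the aliphatic OH is not deprotonated by carbonate.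

Step 10
Reactants: 17 (3R)-8-hydroxy-5-[(2Z)-4-hydroxy-3-methylbut-2-enyl]-3-methyl-6-[(2-methyl-3-oxobutan-2-yl)oxy]-3,4-dihydroisochromen-1-one
Product: 18 (3R)-3-methyl-5-[(2Z)-3-methyl-4-(TBS-oxy)but-2-enyl]-6-[(2-methyl-3-oxobutan-2-yl)oxy]-8-(TBS-oxy)-3,4-dihydroisochromen-1-one
Conditions: TBSCl (2.5 equiv), imidazole, DMF, rt
Reagents that add atoms: tert-butyldimethylsilyl chloride CC(C)(C)[Si](C)(C)Cl
Why: Silylation of the primary allylic alcohol and of the chelated phenol removes both acidic OH groups before the enolate alkylation.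

Step 11
Reactants: 18 (3R)-3-methyl-5-[(2Z)-3-methyl-4-(TBS-oxy)but-2-enyl]-6-[(2-methyl-3-oxobutan-2-yl)oxy]-8-(TBS-oxy)-3,4-dihydroisochromen-1-one; 3 (1Z)-3-bromo-1-iodo-2-methylprop-1-ene
Product: 20 (3R)-6-{[(6Z)-7-iodo-2,6-dimethyl-3-oxohept-6-en-2-yl]oxy}-3-methyl-5-[(2Z)-3-methyl-4-(TBS-oxy)but-2-enyl]-8-(TBS-oxy)-3,4-dihydroisochromen-1-one, via lithium enolate 19 (not isolated)
Conditions: LiN(i-Pr)2 (1.1 equiv), THF, −78 °C; then 3 (1.3 equiv), DMPU, −78 → −40 °C
Reagents that add atoms: none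
Why: Kinetic enolate alkylation: the ketone can enolise only toward its methyl group (the other alpha carbon is quaternary), and the lithium enolate displaces the allylic bromide of 3 by SN2, leaving the alkenyl iodide and its Z geometry intact.

Step 12
Reactants: 20 (3R)-6-{[(6Z)-7-iodo-2,6-dimethyl-3-oxohept-6-en-2-yl]oxy}-3-methyl-5-[(2Z)-3-methyl-4-(TBS-oxy)but-2-enyl]-8-(TBS-oxy)-3,4-dihydroisochromen-1-one
Product: 21 (3R)-6-{[(3S,6Z)-3-hydroxy-7-iodo-2,6-dimethylhept-6-en-2-yl]oxy}-3-methyl-5-[(2Z)-3-methyl-4-(TBS-oxy)but-2-enyl]-8-(TBS-oxy)-3,4-dihydroisochromen-1-one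
Conditions: (R)-2-methyl-CBS-oxazaborolidine (0.3 equiv), catecholborane (2 equiv), toluene, −78 → −40 °C; aq NaHCO3 work-up
Reagents that add atoms: none
Why: Corey–Bakshi–Shibata reduction under reagent control: the oxazaborolidine distinguishes the bulky quaternary aryloxy-substituted carbon from the CH2 chain, and the (R)-catalyst should deliver hydride to the face that gives the (S)-alcohol at C10'.

Step 13
Reactants: 21 (3R)-6-{[(3S,6Z)-3-hydroxy-7-iodo-2,6-dimethylhept-6-en-2-yl]oxy}-3-methyl-5-[(2Z)-3-methyl-4-(TBS-oxy)but-2-enyl]-8-(TBS-oxy)-3,4-dihydroisochromen-1-one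
Product: 22 (3R)-6-{[(3S,6Z)-7-iodo-2,6-dimethyl-3-(TBS-oxy)hept-6-en-2-yl]oxy}-3-methyl-5-[(2Z)-3-methyl-4-(TBS-oxy)but-2-enyl]-8-(TBS-oxy)-3,4-dihydroisochromen-1-one
Conditions: TBSOTf (1.5 equiv), 2,6-lutidine, CH2Cl2, −78 → 0 °C
Reagents that add atoms: tert-butyldimethylsilyl trifluoromethanesulfonate CC(C)(C)[Si](C)(C)OS(=O)(=O)C(F)(F)F
Why: Silyl triflate etherification protects the hindered secondary alcohol so that no alkoxide (which could trigger aryl migration of Smiles type or O-alkylation) is present in the base-mediated ring closure.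

Step 14
Reactants: 22 (3R)-6-{[(3S,6Z)-7-iodo-2,6-dimethyl-3-(TBS-oxy)hept-6-en-2-yl]oxy}-3-methyl-5-[(2Z)-3-methyl-4-(TBS-oxy)but-2-enyl]-8-(TBS-oxy)-3,4-dihydroisochromen-1-one; 23 (methylsulfonyl)benzene
Product: 25 (3R)-6-{[(3S,6Z)-2,6-dimethyl-8-(phenylsulfonyl)-3-(TBS-oxy)oct-6-en-2-yl]oxy}-3-methyl-5-[(2Z)-3-methyl-4-(TBS-oxy)but-2-enyl]-8-(TBS-oxy)-3,4-dihydroisochromen-1-one, via sulfonylmethylzinc chloride 24 (not isolated)
Conditions: 23 (2 equiv), n-BuLi, THF, −78 → 0 °C; ZnCl2 (2.2 equiv); then 22, Pd2(dba)3 (2.5 mol%), XPhos (10 mol%), THF, 60 °C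
Reagents that add atoms: none
Why: Negishi coupling of the alpha-sulfonyl organozinc reagent 24 with the alkenyl iodide forms the C5'–C6' bond with retention of the Z geometry and installs the sulfone that will acidify C5'; the ketone has already been reduced and protected, so no intramolecular aldol is possible.

Step 15
Reactants: 25 (3R)-6-{[(3S,6Z)-2,6-dimethyl-8-(phenylsulfonyl)-3-(TBS-oxy)oct-6-en-2-yl]oxy}-3-methyl-5-[(2Z)-3-methyl-4-(TBS-oxy)but-2-enyl]-8-(TBS-oxy)-3,4-dihydroisochromen-1-one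
Product: 26 (3R)-6-{[(3S,6Z)-2,6-dimethyl-8-(phenylsulfonyl)-3-(TBS-oxy)oct-6-en-2-yl]oxy}-5-[(2Z)-4-hydroxy-3-methylbut-2-enyl]-3-methyl-8-(TBS-oxy)-3,4-dihydroisochromen-1-one
Conditions: PPTS (0.2 equiv), MeOH, rt
Reagents that add atoms: none
Why: Mild acid methanolysis should remove the unhindered primary allylic silyl ether selectively, the aryl and the hindered secondary silyl ethers being much slower under acidic conditions.

Step 16
Reactants: 26 (3R)-6-{[(3S,6Z)-2,6-dimethyl-8-(phenylsulfonyl)-3-(TBS-oxy)oct-6-en-2-yl]oxy}-5-[(2Z)-4-hydroxy-3-methylbut-2-enyl]-3-methyl-8-(TBS-oxy)-3,4-dihydroisochromen-1-one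
Product: 27 (3R)-5-[(2Z)-4-chloro-3-methylbut-2-enyl]-6-{[(3S,6Z)-2,6-dimethyl-8-(phenylsulfonyl)-3-(TBS-oxy)oct-6-en-2-yl]oxy}-3-methyl-8-(TBS-oxy)-3,4-dihydroisochromen-1-one
Conditions: NCS (1.3 equiv), Me2S (1.5 equiv), CH2Cl2, −30 → 0 °C
Reagents that add atoms: N-chlorosuccinimide O=C1CCC(=O)N1Cl
Why: Corey–Kim chlorination converts the primary allylic alcohol into the chloride by SN2 displacement of the alkoxysulfonium ion, without allylic transposition or loss of the Z geometry.

Step 17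
Reactants: 27 (3R)-5-[(2Z)-4-chloro-3-methylbut-2-enyl]-6-{[(3S,6Z)-2,6-dimethyl-8-(phenylsulfonyl)-3-(TBS-oxy)oct-6-en-2-yl]oxy}-3-methyl-8-(TBS-oxy)-3,4-dihydroisochromen-1-one
Product: 29 5'-(phenylsulfonyl)-8,10'-bis-O-TBS-chrysomutanin (both C5' epimers), via potassium sulfonyl carbanion 28 (not isolated)
Conditions: KN(SiMe3)2 (1.1 equiv), THF (0.002 M in 27), −78 → 0 °C
Reagents that add atoms: none
Why: KN(SiMe3)2 removes a C5' proton (alpha to the sulfonyl group and allylic to C6'=C7') to give potassium carbanion 28, which displaces the primary allylic chloride at C4' in an intramolecular SN2 reaction, forming the C4'–C5' bond and with it the complete C15 chain and the macrocycle. The closest known reaction type is the head-to-tail terpenoid coupling of allylic sulfone anions with allylic halides and its intramolecular version used to close 14-membered terpenoid carbocycles. The ring closes in the 14-exo-tet mode, helped by the ortho arrangement of the two arms on the benzene ring and by high dilution, which suppresses intermolecular alkylation. The only new stereocenter, C5', is formed without control and is irrelevant because the sulfonyl group is removed in step 18. The step needs alpha- rather than gamma-alkylation of the allyl anion and SN2 rather than SN2' attack on the chloride; both should be secured because the alternative carbons (C7' and C2') are the more substituted ends and the negative charge is held next to sulfur. Both Z alkenes should be retained because neither allyl unit passes through a metal-allyl or cationic intermediate, and the silyl ethers at O8 and O10' leave the sulfone CH2 as the only acidic site.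

Step 18
Reactants: 29 5'-(phenylsulfonyl)-8,10'-bis-O-TBS-chrysomutanin (both C5' epimers)
Product: 30 8,10'-bis-O-TBS-chrysomutanin
Conditions: Pd(PPh3)4 (10 mol%), NaBH4 (4 equiv), THF/i-PrOH, 0 °C → rt
Reagents that add atoms: none
Why: Palladium-catalysed hydride desulfonylation: zerovalent palladium ionises the allylic sulfone to an allylpalladium sulfinate and borohydride should deliver hydride to the less substituted terminus C5', so that the C6'=C7' alkene stays in place and Z, while NaBH4 at this temperature leaves the lactone alone.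

Step 19
Reactants: 30 8,10'-bis-O-TBS-chrysomutanin
Product: 31 chrysomutanin
Conditions: Bu4NF (3 equiv), AcOH (3 equiv), THF, rt → 40 °C
Reagents that add atoms: none
Why: Fluoride-mediated desilylation cleaves the aryl and the secondary silyl ether; the acetic acid buffer keeps the lactone and the tertiary aryl ether safe from alkoxide-driven side reactions.

**Compound list**
1 | prop-2-yn-1-ol | C#CCO | starting material
2 | (2Z)-3-iodo-2-methylprop-2-en-1-ol | OC/C(C)=C\I | intermediate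
3 | (1Z)-3-bromo-1-iodo-2-methylprop-1-ene | BrC/C(C)=C\I | intermediate
4 | 5-bromobenzene-1,3-diol | Oc1cc(O)cc(Br)c1 | starting material
5 | 1-bromo-3,5-bis(methoxymethoxy)benzene | COCOc1cc(Br)cc(OCOC)c1 | intermediate
6 | (R)-2-methyloxirane | C[C@@H]1CO1 | starting material
7 | [3,5-bis(methoxymethoxy)phenyl]magnesium bromide | COCOc1cc([Mg]Br)cc(OCOC)c1 | intermediate
8 | (2R)-1-[3,5-bis(methoxymethoxy)phenyl]propan-2-ol | C[C@@H](O)Cc1cc(OCOC)cc(OCOC)c1 | intermediate
9 | (2R)-1-[2,6-dibromo-3,5-bis(methoxymethoxy)phenyl]propan-2-ol | C[C@@H](O)Cc1c(Br)c(OCOC)cc(OCOC)c1Br | intermediate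
10 | lithium (2R)-1-[2-bromo-6-lithio-3,5-bis(methoxymethoxy)phenyl]propan-2-olate | C[C@@H](O[Li])Cc1c([Li])c(OCOC)cc(OCOC)c1Br | intermediate
11 | 3-bromo-2-[(2R)-2-hydroxypropyl]-4,6-bis(methoxymethoxy)benzoic acid | C[C@@H](O)Cc1c(Br)c(OCOC)cc(OCOC)c1C(=O)O | intermediate
12 | (3R)-5-bromo-6,8-bis(methoxymethoxy)-3-methyl-3,4-dihydroisochromen-1-one | Brc1c(OCOC)cc(OCOC)c2c1C[C@@H](C)OC2=O | intermediate
13 | (3R)-6,8-bis(methoxymethoxy)-3-methyl-5-[(pinacolatoboryl)methyl]-3,4-dihydroisochromen-1-one | CC1(C)OB(Cc2c(OCOC)cc(OCOC)c3c2C[C@@H](C)OC3=O)OC1(C)C | intermediate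
14 | (3R)-5-[(2Z)-4-hydroxy-3-methylbut-2-enyl]-6,8-bis(methoxymethoxy)-3-methyl-3,4-dihydroisochromen-1-one | OC/C(C)=C\Cc1c(OCOC)cc(OCOC)c2c1C[C@@H](C)OC2=O | intermediate
15 | (3R)-6,8-dihydroxy-5-[(2Z)-4-hydroxy-3-methylbut-2-enyl]-3-methyl-3,4-dihydroisochromen-1-one | OC/C(C)=C\Cc1c(O)cc(O)c2c1C[C@@H](C)OC2=O | intermediate
16 | 3-bromo-3-methylbutan-2-one | CC(=O)C(C)(C)Br | starting material
17 | (3R)-8-hydroxy-5-[(2Z)-4-hydroxy-3-methylbut-2-enyl]-3-methyl-6-[(2-methyl-3-oxobutan-2-yl)oxy]-3,4-dihydroisochromen-1-one | OC/C(C)=C\Cc1c(OC(C)(C)C(C)=O)cc(O)c2c1C[C@@H](C)OC2=O | intermediate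
18 | (3R)-3-methyl-5-[(2Z)-3-methyl-4-(TBS-oxy)but-2-enyl]-6-[(2-methyl-3-oxobutan-2-yl)oxy]-8-(TBS-oxy)-3,4-dihydroisochromen-1-one | CC(C)(C)[Si](C)(C)OC/C(C)=C\Cc1c(OC(C)(C)C(C)=O)cc(O[Si](C)(C)C(C)(C)C)c2c1C[C@@H](C)OC2=O | intermediate
19 | lithium enolate of 18 (lithium 3-aryloxy-3-methylbut-1-en-2-olate) | CC(C)(C)[Si](C)(C)OC/C(C)=C\Cc1c(OC(C)(C)C(=C)O[Li])cc(O[Si](C)(C)C(C)(C)C)c2c1C[C@@H](C)OC2=O | intermediate
20 | (3R)-6-{[(6Z)-7-iodo-2,6-dimethyl-3-oxohept-6-en-2-yl]oxy}-3-methyl-5-[(2Z)-3-methyl-4-(TBS-oxy)but-2-enyl]-8-(TBS-oxy)-3,4-dihydroisochromen-1-one | CC(C)(C)[Si](C)(C)OC/C(C)=C\Cc1c(OC(C)(C)C(=O)CC/C(C)=C\I)cc(O[Si](C)(C)C(C)(C)C)c2c1C[C@@H](C)OC2=O | intermediate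
21 | (3R)-6-{[(3S,6Z)-3-hydroxy-7-iodo-2,6-dimethylhept-6-en-2-yl]oxy}-3-methyl-5-[(2Z)-3-methyl-4-(TBS-oxy)but-2-enyl]-8-(TBS-oxy)-3,4-dihydroisochromen-1-one | CC(C)(C)[Si](C)(C)OC/C(C)=C\Cc1c(OC(C)(C)[C@@H](O)CC/C(C)=C\I)cc(O[Si](C)(C)C(C)(C)C)c2c1C[C@@H](C)OC2=O | intermediate
22 | (3R)-6-{[(3S,6Z)-7-iodo-2,6-dimethyl-3-(TBS-oxy)hept-6-en-2-yl]oxy}-3-methyl-5-[(2Z)-3-methyl-4-(TBS-oxy)but-2-enyl]-8-(TBS-oxy)-3,4-dihydroisochromen-1-one | CC(C)(C)[Si](C)(C)OC/C(C)=C\Cc1c(OC(C)(C)[C@@H](O[Si](C)(C)C(C)(C)C)CC/C(C)=C\I)cc(O[Si](C)(C)C(C)(C)C)c2c1C[C@@H](C)OC2=O | intermediate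
23 | (methylsulfonyl)benzene (methyl phenyl sulfone) | CS(=O)(=O)c1ccccc1 | starting material
24 | chloro[(phenylsulfonyl)methyl]zinc | Cl[Zn]CS(=O)(=O)c1ccccc1 | intermediate
25 | (3R)-6-{[(3S,6Z)-2,6-dimethyl-8-(phenylsulfonyl)-3-(TBS-oxy)oct-6-en-2-yl]oxy}-3-methyl-5-[(2Z)-3-methyl-4-(TBS-oxy)but-2-enyl]-8-(TBS-oxy)-3,4-dihydroisochromen-1-one | CC(C)(C)[Si](C)(C)OC/C(C)=C\Cc1c(OC(C)(C)[C@@H](O[Si](C)(C)C(C)(C)C)CC/C(C)=C\CS(=O)(=O)c3ccccc3)cc(O[Si](C)(C)C(C)(C)C)c2c1C[C@@H](C)OC2=O | intermediate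
26 | (3R)-6-{[(3S,6Z)-2,6-dimethyl-8-(phenylsulfonyl)-3-(TBS-oxy)oct-6-en-2-yl]oxy}-5-[(2Z)-4-hydroxy-3-methylbut-2-enyl]-3-methyl-8-(TBS-oxy)-3,4-dihydroisochromen-1-one | OC/C(C)=C\Cc1c(OC(C)(C)[C@@H](O[Si](C)(C)C(C)(C)C)CC/C(C)=C\CS(=O)(=O)c3ccccc3)cc(O[Si](C)(C)C(C)(C)C)c2c1C[C@@H](C)OC2=O | intermediate
27 | (3R)-5-[(2Z)-4-chloro-3-methylbut-2-enyl]-6-{[(3S,6Z)-2,6-dimethyl-8-(phenylsulfonyl)-3-(TBS-oxy)oct-6-en-2-yl]oxy}-3-methyl-8-(TBS-oxy)-3,4-dihydroisochromen-1-one | ClC/C(C)=C\Cc1c(OC(C)(C)[C@@H](O[Si](C)(C)C(C)(C)C)CC/C(C)=C\CS(=O)(=O)c3ccccc3)cc(O[Si](C)(C)C(C)(C)C)c2c1C[C@@H](C)OC2=O | intermediate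
28 | potassium salt of 27 deprotonated at C5' (the CH2 next to sulfur) | ClC/C(C)=C\Cc1c(OC(C)(C)[C@@H](O[Si](C)(C)C(C)(C)C)CC/C(C)=C\[CH-]S(=O)(=O)c3ccccc3)cc(O[Si](C)(C)C(C)(C)C)c2c1C[C@@H](C)OC2=O.[K+] | intermediate
29 | 5'-(phenylsulfonyl)-8,10'-bis-O-TBS-chrysomutanin (both C5' epimers) | C/C1=C/Cc2c(cc(O[Si](C)(C)C(C)(C)C)c3c2C[C@@H](C)OC3=O)OC(C)(C)[C@@H](O[Si](C)(C)C(C)(C)C)CC/C(C)=C\C(S(=O)(=O)c4ccccc4)C1 | intermediate
30 | 8,10'-bis-O-TBS-chrysomutanin | C/C1=C/Cc2c(cc(O[Si](C)(C)C(C)(C)C)c3c2C[C@@H](C)OC3=O)OC(C)(C)[C@@H](O[Si](C)(C)C(C)(C)C)CC/C(C)=C\CC1 | intermediate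
31 | chrysomutanin | C/C1=C/Cc2c(cc(O)c3c2C[C@@H](C)OC3=O)OC(C)(C)[C@@H](O)CC/C(C)=C\CC1 | target

**Step count and risks**
Total step count: 19. Longest linear sequence: 17 steps (steps 3–19, from 5-bromobenzene-1,3-diol 4).

Step 17 (ring closure). What may go wrong: intermolecular alkylation (oligomerisation) outrunning the 14-membered ring closure, or base-induced 1,4-elimination of HCl from the allylic chloride. Fallback: the same bond is closed under palladium templating (Tsuji–Trost macrocyclisation) instead of by a free carbanion. The fallback sets out from alcohol 26, which with ClCO2Me and pyridine should give the allylic methyl carbonate F1. With Pd(PPh3)4 and dppe in THF at high dilution and 60 °C, ionisation releases CO2 and methoxide; the methoxide deprotonates the sulfone, and the carbanion should attack the CH2 terminus of the allylpalladium unit. The route is rejoined at 29. The Z geometry at C2'=C3' would have to be confirmed, since the allylpalladium unit can equilibrate.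

Step 18 (desulfonylation). What may go wrong: slow ionisation of the hindered secondary allylic sulfone with the mild hydride donor, or hydride delivery at the wrong allyl terminus with migration of the alkene. Fallback: the strongest and most regio-faithful hydride donor is used and reduction of the lactone is accepted and then reversed. The fallback sets out from 29: PdCl2(dppp) with excess LiBHEt3 in THF at 0 °C should remove the sulfonyl group and reduce the lactone, giving the desulfonylated diol F2. Oxidative lactonisation with TEMPO (cat.) and PhI(OAc)2 in CH2Cl2 (primary benzylic alcohol to aldehyde, lactol, lactone) rejoins the route at 30.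

Step 14 (sulfonylmethyl Negishi coupling). What may go wrong: sluggish transmetalation or premature protonation of the alpha-sulfonyl zinc reagent, so that the alkenyl iodide is not converted. Fallback: C5' is introduced at the alcohol oxidation level and the sulfone is added by substitution. The fallback sets out from 22: Stille coupling with (tributylstannyl)methanol (Pd(PPh3)4, 1,4-dioxane, 90 °C) should give the allylic alcohol F3 with retention of the Z geometry. Corey–Kim chlorination then gives the allylic chloride F4, and PhSO2Na in DMF (SN2 at the primary allylic carbon) rejoins the route at 25.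

Further compounds
F1 | step 17 | methyl carbonate of alcohol 26: (3R)-6-{[(3S,6Z)-2,6-dimethyl-8-(phenylsulfonyl)-3-(TBS-oxy)oct-6-en-2-yl]oxy}-5-[(2Z)-4-(methoxycarbonyloxy)-3-methylbut-2-enyl]-3-methyl-8-(TBS-oxy)-3,4-dihydroisochromen-1-one | COC(=O)OC/C(C)=C\Cc1c(OC(C)(C)[C@@H](O[Si](C)(C)C(C)(C)C)CC/C(C)=C\CS(=O)(=O)c3ccccc3)cc(O[Si](C)(C)C(C)(C)C)c2c1C[C@@H](C)OC2=O
F2 | step 18 | desulfonylated diol: 8,10'-bis-O-TBS-chrysomutanin with the lactone reduced to a benzylic CH2OH on C8a and a free (R)-2-hydroxypropyl group on C4a | C/C1=C/Cc2c(cc(O[Si](C)(C)C(C)(C)C)c(CO)c2C[C@@H](C)O)OC(C)(C)[C@@H](O[Si](C)(C)C(C)(C)C)CC/C(C)=C\CC1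
F3 | step 14 | (3R)-6-{[(3S,6Z)-8-hydroxy-2,6-dimethyl-3-(TBS-oxy)oct-6-en-2-yl]oxy}-3-methyl-5-[(2Z)-3-methyl-4-(TBS-oxy)but-2-enyl]-8-(TBS-oxy)-3,4-dihydroisochromen-1-one | CC(C)(C)[Si](C)(C)OC/C(C)=C\Cc1c(OC(C)(C)[C@@H](O[Si](C)(C)C(C)(C)C)CC/C(C)=C\CO)cc(O[Si](C)(C)C(C)(C)C)c2c1C[C@@H](C)OC2=O
F4 | step 14 | (3R)-6-{[(3S,6Z)-8-chloro-2,6-dimethyl-3-(TBS-oxy)oct-6-en-2-yl]oxy}-3-methyl-5-[(2Z)-3-methyl-4-(TBS-oxy)but-2-enyl]-8-(TBS-oxy)-3,4-dihydroisochromen-1-one | CC(C)(C)[Si](C)(C)OC/C(C)=C\Cc1c(OC(C)(C)[C@@H](O[Si](C)(C)C(C)(C)C)CC/C(C)=C\CCl)cc(O[Si](C)(C)C(C)(C)C)c2c1C[C@@H](C)OC2=O
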